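## Retrosynthetic overview

1. The strategy rests on the 2-alkyl-5-methylhydroquinone ring. Going round from the ring carbon that carries the C1 methylene, the atoms are CH, C–O, C–CH3, CH and C–OH: the two carbons of a terminal alkyne, a methoxycarbene carbon, the two carbons of an isopropenyl group and one CO. The arene is therefore made last, by Dötz benzannulation of alkyne 24 with pentacarbonyl[methoxy(prop-1-en-2-yl)carbene]chromium 29, followed by oxidation to the quinone and reduction.
2. Alkyne 24 (C2–OAc, C3–OH, C3a–OAc) comes from allylic alcohol 21 by hydroxyl-directed epoxidation of its 1,1-disubstituted alkene, acetolysis of the epoxide at C3a and acetylation. C2 is set earlier, by asymmetric propargylation of 2-bromoacrolein (17).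
3. The 2,8-dioxabicyclo[3.2.1]octane ketal is closed from γ-lactone 14 and the vinyllithium made from 17. The tetrahydrofuran ring (C4–O–C7) is already present in the lactol; the 1,3-dioxane ring (C4–O–C9) closes under mild acid.
4. Lactone 14 takes C7 from (R)-linalool and C9 from a Nozaki–Hiyama–Kishi coupling with vinyl iodide 11, then oxidation and CBS reduction.
5. Ring order: bicyclic ketal (step 10), then the benzene ring (step 16).

Key step: step 16

## Remarks and assumptions

- Numbering used below: C1 benzylic CH2, C2 CH(OAc), C3 tertiary carbinol with its CH2OAc carbon C3a, C4 ketal carbon, C5, C6, C7 (C–CH3), C8, C9 (CH–O), C10=C11. The target is (2R,3S,4R,7R,9S,10E).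
- Bk = (1R,3S,5R)-3-[(1E)-2,6-dimethylhepta-1,5-dien-1-yl]-5-methyl-2,8-dioxabicyclo[3.2.1]octan-1-yl. Its ring atoms are C1 = C4, O2, C3 = C9, C4 = C8, C5 = C7, C6 and C7 = C6 and C5, O8.
- Assumption: commercial (R)-(−)-linalool is used at high enantiomeric purity. In step 9 the ligand antipode that gives (R)-17 is used, and the assignment is checked on 17 by Mosher ester analysis.

## Route

Step 1
Reactants: 1 (R)-linalool
Product: 3 (5R)-5-ethenyl-5-methyldihydrofuran-2(3H)-one, via lactol 2 (not isolated)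
Conditions: O3 (1 equiv, Sudan red 7B end point), CH2Cl2, −78 °C; Me2S, −78 °C to rt, concentrate; then TEMPO (10 mol%), PhI(OAc)2 (1.3 equiv), CH2Cl2, rt
Reagents that add atoms: ozone, [O-][O+]=O
Why: Ozone attacks the electron-rich trisubstituted alkene much faster than the vinyl group, the resulting C4 aldehyde closes on the tertiary C7 hydroxyl as a five-membered lactol, and the oxoammonium oxidation then gives the γ-lactone with C7 untouched.

Step 2
Reactants: 3 (5R)-5-ethenyl-5-methyldihydrofuran-2(3H)-one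
Product: 5 (5R)-5-(2-hydroxyethyl)-5-methyldihydrofuran-2(3H)-one, via alkylborane 4 (not isolated)
Conditions: 9-BBN (1.3 equiv), THF, 0 °C to rt; then H2O2, aq NaOAc, 0 °C to rt
Reagents that add atoms: hydrogen peroxide, OO
Why: In this hydroboration–oxidation 9-BBN places boron on the terminal vinyl carbon without reducing the lactone, and buffered peroxide replaces boron by hydroxyl with the lactone intact.

Step 3
Reactants: 5 (5R)-5-(2-hydroxyethyl)-5-methyldihydrofuran-2(3H)-one
Product: 6 [(2R)-2-methyl-5-oxotetrahydrofuran-2-yl]acetaldehyde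
Conditions: Dess–Martin periodinane, CH2Cl2, 0 °C to rt
Reagents that add atoms: none
Why: Dess–Martin oxidation stops at the aldehyde under neutral conditions, which should avoid β-elimination of the lactone carboxylate from this β-acyloxy aldehyde.

Step 4
Reactants: 7 5-bromo-2-methylpent-2-ene; 8 lithium acetylide–ethylenediamine complex
Product: 9 6-methylhept-5-en-1-yne
Conditions: DMSO, 10 °C to rt
Reagents that add atoms: none
Why: SN2 alkylation of lithium acetylide by a primary bromide in DMSO is a standard terminal alkyne synthesis.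

Step 5
Reactants: 9 6-methylhept-5-en-1-yne
Product: 11 (1E)-1-iodo-2,6-dimethylhepta-1,5-diene, via alkenylalane 10 (not isolated)
Conditions: Me3Al (2 equiv), Cp2ZrCl2 (20 mol%), CH2Cl2, 0 °C to rt; then I2, THF, −30 to 0 °C
Reagents that add atoms: trimethylaluminium, C[Al](C)C; iodine, II
Why: Negishi carboalumination adds methyl and aluminium syn across the terminal alkyne with aluminium on the terminal carbon, and iodinolysis with retention gives the E trisubstituted vinyl iodide.

Step 6
Reactants: 6 [(2R)-2-methyl-5-oxotetrahydrofuran-2-yl]acetaldehyde; 11 (1E)-1-iodo-2,6-dimethylhepta-1,5-diene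
Product: 12 (5R)-5-[(3E)-2-hydroxy-4,8-dimethylnona-3,7-dien-1-yl]-5-methyldihydrofuran-2(3H)-one as both C9 epimers
Conditions: CrCl2 (4 equiv), NiCl2 (1 mol%), DMF, rt
Reagents that add atoms: none
Why: In this Nozaki–Hiyama–Kishi coupling the organochromium species formed from 11 adds to the aldehyde only, with retention of the E geometry and without touching the lactone, and the unselective C9 carbinol is corrected in the next two steps.

Step 7
Reactants: 12 (5R)-5-[(3E)-2-hydroxy-4,8-dimethylnona-3,7-dien-1-yl]-5-methyldihydrofuran-2(3H)-one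
Product: 13 (5R)-5-[(3E)-4,8-dimethyl-2-oxonona-3,7-dien-1-yl]-5-methyldihydrofuran-2(3H)-one
Conditions: Dess–Martin periodinane, CH2Cl2, 0 °C to rt
Reagents that add atoms: none
Why: Dess–Martin oxidation of the allylic alcohol gives the enone under neutral conditions, so the β-acyloxy ketone should not eliminate.

Step 8
Reactants: 13 (5R)-5-[(3E)-4,8-dimethyl-2-oxonona-3,7-dien-1-yl]-5-methyldihydrofuran-2(3H)-one
Product: 14 (5R)-5-[(2S,3E)-2-hydroxy-4,8-dimethylnona-3,7-dien-1-yl]-5-methyldihydrofuran-2(3H)-one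
Conditions: (R)-2-methyl-CBS-oxazaborolidine (0.5 equiv), catecholborane (1.5 equiv), toluene, −78 °C
Reagents that add atoms: none
Why: In this Corey–Bakshi–Shibata reduction the (R)-oxazaborolidine binds the enone with the alkenyl group as the large substituent and delivers hydride to give the (S)-carbinol at C9 by reagent control, while catecholborane leaves the lactone and the alkenes alone.

Step 9
Reactants: 15 2-bromoacrolein; 16 4,4,5,5-tetramethyl-2-[3-(trimethylsilyl)prop-2-yn-1-yl]-1,3,2-dioxaborolane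
Product: 17 (3R)-2-bromo-6-(trimethylsilyl)hex-1-en-5-yn-3-ol
Conditions: Cu(O2CiPr)2 (5 mol%), LiOtBu (8 mol%), MeO-BIBOP (6 mol%, antipode giving the R alcohol), THF, −60 to −30 °C; aq NH4Cl
Reagents that add atoms: none
Why: In this Cu(O2CiPr)2-catalysed asymmetric propargylation the boronate is transmetallated to an allenylcopper species that adds SE2' to the aldehyde inside the chiral bisphosphine pocket, which gives the silyl-capped homopropargylic alcohol and sets C2 by ligand control.

Step 10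
Reactants: 17 (3R)-2-bromo-6-(trimethylsilyl)hex-1-en-5-yn-3-ol; 14 (5R)-5-[(2S,3E)-2-hydroxy-4,8-dimethylnona-3,7-dien-1-yl]-5-methyldihydrofuran-2(3H)-one
Product: 20 (3R)-2-Bk-6-(trimethylsilyl)hex-1-en-5-yn-3-ol, via dilithio alkoxide 18 (not isolated), via open-chain hydroxy enone 19 (not isolated)
Conditions: 17 (2.2 equiv), tBuLi (6.6 equiv), Et2O, −78 °C; 14, THF, −78 °C; AcOH, −78 °C; then PPTS (20 mol%), 4 Å MS, CH2Cl2, rt
Reagents that add atoms: none
Why: Deprotonation and bromine–lithium exchange give an alkoxide-bearing vinyllithium that adds once to the γ-lactone (one equivalent being spent on the C9 hydroxyl), and mild acid then ionises the resulting lactol to a cyclic oxocarbenium ion that the C9 hydroxyl captures, so the tetrahydrofuran ring is kept and the 1,3-dioxane ring closes with C4 fixed by C7 and the alkenyl group equatorial.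

Step 11
Reactants: 20 (3R)-2-Bk-6-(trimethylsilyl)hex-1-en-5-yn-3-ol
Product: 21 (3R)-2-Bk-hex-1-en-5-yn-3-ol
Conditions: K2CO3 (0.3 equiv), MeOH, rt
Reagents that add atoms: none
Why: Base-catalysed methanolysis of the alkynyl C–Si bond frees the terminal alkyne at a stage where no ester is present.

Step 12
Reactants: 21 (3R)-2-Bk-hex-1-en-5-yn-3-ol
Product: 22 (1R)-1-[(2S)-2-Bk-oxiran-2-yl]but-3-yn-1-ol
Conditions: VO(acac)2 (5 mol%), tBuOOH (1.5 equiv, in decane), CH2Cl2, 0 °C to rt
Reagents that add atoms: tert-butyl hydroperoxide, CC(C)(C)OO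
Why: The VO(acac)2-catalysed hydroxyl-directed epoxidation touches only the allylic alkene, and allylic 1,2-strain between the C1 methylene and the bulky ketal carbon forces the C2 hydrogen into the alkene plane, which should give the erythro epoxy alcohol, that is, the (S) configuration needed at C3.

Step 13
Reactants: 22 (1R)-1-[(2S)-2-Bk-oxiran-2-yl]but-3-yn-1-ol
Product: 23 (2S,3R)-2-Bk-2,3-dihydroxyhex-5-yn-1-yl acetate
Conditions: Ti(OiPr)4 (1.5 equiv), AcOH (2 equiv), CH2Cl2, rt
Reagents that add atoms: acetic acid, CC(=O)O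
Why: In this titanium-assisted opening of a 2,3-epoxy alcohol by a carboxylic acid, Ti(OiPr)4 bridges the C2 alkoxide and the epoxide oxygen and acetate attacks the unhindered CH2 terminus C3a, so C3 keeps its configuration and emerges as the free tertiary alcohol.

Step 14
Reactants: 23 (2S,3R)-2-Bk-2,3-dihydroxyhex-5-yn-1-yl acetate
Product: 24 (2S,3R)-2-Bk-2-hydroxyhex-5-yne-1,3-diyl diacetate
Conditions: Ac2O, pyridine, DMAP (10 mol%), CH2Cl2, 0 °C to rt
Reagents that add atoms: acetic anhydride, CC(=O)OC(C)=O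
Why: DMAP-catalysed acetylation takes the secondary C2 hydroxyl while the tertiary C3 hydroxyl between two fully substituted carbons stays free, and any acetyl migration between C3a and C2 in step 13 converges on the same diacetate.

Step 15
Reactants: 25 2-bromopropene; 26 Cr(CO)6
Product: 29 pentacarbonyl[methoxy(prop-1-en-2-yl)carbene]chromium, via isopropenyllithium 27 (not isolated), via lithium acylchromate 28 (not isolated)
Conditions: tBuLi (2 equiv), Et2O, −78 °C; 26, Et2O, 0 °C to rt; then Me3OBF4, CH2Cl2/H2O, 0 °C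
Reagents that add atoms: trimethyloxonium tetrafluoroborate, C[O+](C)C.F[B-](F)(F)F
Why: In this Fischer carbene synthesis isopropenyllithium adds to a carbonyl ligand of Cr(CO)6 and the acylchromate is O-methylated by the oxonium salt.

Step 16
Reactants: 24 (2S,3R)-2-Bk-2-hydroxyhex-5-yne-1,3-diyl diacetate; 29 pentacarbonyl[methoxy(prop-1-en-2-yl)carbene]chromium
Product: 31 (2S,3R)-2-Bk-2-hydroxy-4-(2-hydroxy-5-methoxy-4-methylphenyl)butane-1,3-diyl diacetate, via arene tricarbonylchromium complex 30 (not isolated)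
Conditions: 29 (1.8 equiv), THF (0.05 M), 50 °C, Ar; then air, CH2Cl2, silica gel, rt
Reagents that add atoms: none
Why: Thermal loss of one CO from 29 opens a site for the alkyne, which inserts into the Cr=C bond with its unsubstituted carbon bonded to the carbene carbon; CO insertion then gives a chromium-bound dienylketene, six-electron electrocyclization onto the isopropenyl CH2 and tautomerization give the 4-methoxyphenol as its Cr(CO)3 complex 30, and air removes the metal. This is the Dötz benzannulation of an alkenyl(alkoxy)carbene chromium complex with a terminal alkyne, the best-behaved combination of that reaction. The one new ring, the benzene ring, closes by 6π electrocyclization of the dienylketene (bond between the ketene carbon and the isopropenyl CH2) after the two insertions have made the other two ring C–C bonds. No stereocentre is formed, and the five existing ones are remote from the alkyne and not epimerisable under neutral conditions at 50 °C. The step needs regioselective insertion, which the terminal alkyne secures sterically (side chain ortho to the new OH, OMe para), and chemoselectivity, which rests on the two trisubstituted alkenes, the acetates and the ketal being inert to the carbene and on the crowded tertiary C3 hydroxyl being too slow to intercept the ketene before the fast electrocyclization.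

Step 17
Reactants: 31 (2S,3R)-2-Bk-2-hydroxy-4-(2-hydroxy-5-methoxy-4-methylphenyl)butane-1,3-diyl diacetate
Product: 32 (2S,3R)-2-Bk-2-hydroxy-4-(4-methyl-3,6-dioxocyclohexa-1,4-dien-1-yl)butane-1,3-diyl diacetate
Conditions: (NH4)2Ce(NO3)6 (2.2 equiv), MeCN/H2O, 0 °C, 10 min
Reagents that add atoms: water, O
Why: The cerium reagent oxidises the 4-methoxyphenol to the 1,4-benzoquinone within minutes by two one-electron oxidations, attack of water and loss of methanol, under conditions that isolated trisubstituted alkenes, the ketal and the acetates should tolerate.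

Step 18
Reactants: 32 (2S,3R)-2-Bk-2-hydroxy-4-(4-methyl-3,6-dioxocyclohexa-1,4-dien-1-yl)butane-1,3-diyl diacetate
Product: 33 (2S,3R)-2-Bk-4-(2,5-dihydroxy-4-methylphenyl)-2-hydroxybutane-1,3-diyl diacetate
Conditions: Na2S2O4, Et2O/H2O, rt, Ar
Reagents that add atoms: none
Why: Two-phase dithionite reduction converts the quinone into the hydroquinone under neutral conditions, so the acetates and the ketal are untouched and the air-sensitive hydroquinone is formed last.

## Compound list

1 | (R)-linalool, (3R)-3,7-dimethylocta-1,6-dien-3-ol | CC(C)=CCC[C@@](C)(O)C=C | starting material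
2 | (5R)-5-ethenyl-5-methyltetrahydrofuran-2-ol (lactol, both anomers) | C=C[C@@]1(C)CCC(O)O1 | intermediate
3 | (5R)-5-ethenyl-5-methyldihydrofuran-2(3H)-one | C=C[C@@]1(C)CCC(=O)O1 | intermediate
4 | 9-{2-[(2S)-2-methyl-5-oxotetrahydrofuran-2-yl]ethyl}-9-borabicyclo[3.3.1]nonane (same arrangement at C7, descriptor changed by the priority rules) | O=C1CC[C@](C)(CCB2C3CCCC2CCC3)O1 | intermediate
5 | (5R)-5-(2-hydroxyethyl)-5-methyldihydrofuran-2(3H)-one | OCC[C@@]1(C)CCC(=O)O1 | intermediate
6 | [(2R)-2-methyl-5-oxotetrahydrofuran-2-yl]acetaldehyde | O=CC[C@@]1(C)CCC(=O)O1 | intermediate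
7 | 5-bromo-2-methylpent-2-ene | CC(C)=CCCBr | starting material
8 | lithium acetylide–ethylenediamine complex | [Li]C#C.NCCN | starting material
9 | 6-methylhept-5-en-1-yne | C#CCCC=C(C)C | intermediate
10 | [(1E)-2,6-dimethylhepta-1,5-dien-1-yl]dimethylalane | C[Al](C)/C=C(\C)CCC=C(C)C | intermediate
11 | (1E)-1-iodo-2,6-dimethylhepta-1,5-diene | I/C=C(\C)CCC=C(C)C | intermediate
12 | (5R)-5-[(3E)-2-hydroxy-4,8-dimethylnona-3,7-dien-1-yl]-5-methyldihydrofuran-2(3H)-one, both C9 epimers | CC(C)=CCC/C(C)=C/C(O)C[C@@]1(C)CCC(=O)O1 | intermediate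
13 | (5R)-5-[(3E)-4,8-dimethyl-2-oxonona-3,7-dien-1-yl]-5-methyldihydrofuran-2(3H)-one | CC(C)=CCC/C(C)=C/C(=O)C[C@@]1(C)CCC(=O)O1 | intermediate
14 | (5R)-5-[(2S,3E)-2-hydroxy-4,8-dimethylnona-3,7-dien-1-yl]-5-methyldihydrofuran-2(3H)-one | CC(C)=CCC/C(C)=C/[C@@H](O)C[C@@]1(C)CCC(=O)O1 | intermediate
15 | 2-bromoacrolein (2-bromoprop-2-enal) | C=C(Br)C=O | starting material
16 | 4,4,5,5-tetramethyl-2-[3-(trimethylsilyl)prop-2-yn-1-yl]-1,3,2-dioxaborolane | C[Si](C)(C)C#CCB1OC(C)(C)C(C)(C)O1 | starting material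
17 | (3R)-2-bromo-6-(trimethylsilyl)hex-1-en-5-yn-3-ol | C[Si](C)(C)C#CC[C@@H](O)C(Br)=C | intermediate
18 | dilithio derivative of 17 (2-lithioalkene, lithium alkoxide) | [Li]C(=C)[C@H](O[Li])CC#C[Si](C)(C)C | intermediate
19 | (4R,9R,11S,12E)-4,9,11-trihydroxy-9,13,17-trimethyl-5-methylidene-1-(trimethylsilyl)octadeca-12,16-dien-1-yn-6-one, in equilibrium with its five-membered lactol | C[Si](C)(C)C#CC[C@@H](O)C(=C)C(=O)CC[C@@](C)(O)C[C@H](O)/C=C(\C)CCC=C(C)C | intermediate
20 | (3R)-2-Bk-6-(trimethylsilyl)hex-1-en-5-yn-3-ol | C[Si](C)(C)C#CC[C@@H](O)C(=C)[C@]12CC[C@](C)(C[C@@H](/C=C(\C)CCC=C(C)C)O1)O2 | intermediate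
21 | (3R)-2-Bk-hex-1-en-5-yn-3-ol | C#CC[C@@H](O)C(=C)[C@]12CC[C@](C)(C[C@@H](/C=C(\C)CCC=C(C)C)O1)O2 | intermediate
22 | (1R)-1-[(2S)-2-Bk-oxiran-2-yl]but-3-yn-1-ol | C#CC[C@@H](O)[C@@]3(CO3)[C@]12CC[C@](C)(C[C@@H](/C=C(\C)CCC=C(C)C)O1)O2 | intermediate
23 | (2S,3R)-2-Bk-2,3-dihydroxyhex-5-yn-1-yl acetate | CC(=O)OC[C@](O)([C@H](O)CC#C)[C@]12CC[C@](C)(C[C@@H](/C=C(\C)CCC=C(C)C)O1)O2 | intermediate
24 | (2S,3R)-2-Bk-2-hydroxyhex-5-yne-1,3-diyl diacetate | CC(=O)OC[C@](O)([C@@H](CC#C)OC(C)=O)[C@]12CC[C@](C)(C[C@@H](/C=C(\C)CCC=C(C)C)O1)O2 | intermediate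
25 | 2-bromopropene | CC(Br)=C | starting material
26 | hexacarbonylchromium, Cr(CO)6 | O=C=[Cr](=C=O)(=C=O)(=C=O)(=C=O)=C=O | starting material
27 | isopropenyllithium (prop-1-en-2-yllithium) | [Li]C(C)=C | intermediate
28 | lithium pentacarbonyl(2-methylprop-2-enoyl)chromate | [Li+].[O-]C(C(C)=C)=[Cr](=C=O)(=C=O)(=C=O)(=C=O)=C=O | intermediate
29 | pentacarbonyl[methoxy(prop-1-en-2-yl)carbene]chromium | COC(C(C)=C)=[Cr](=C=O)(=C=O)(=C=O)(=C=O)=C=O | intermediate
30 | tricarbonylchromium complex of 31, Cr(CO)3 bound η6 to the new arene | CC(=O)OC[C@](O)([C@@H](Cc3cc(OC)c(C)cc3O)OC(C)=O)[C@]12CC[C@](C)(C[C@@H](/C=C(\C)CCC=C(C)C)O1)O2.[Cr].[C-]#[O+].[C-]#[O+].[C-]#[O+] | intermediate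
31 | (2S,3R)-2-Bk-2-hydroxy-4-(2-hydroxy-5-methoxy-4-methylphenyl)butane-1,3-diyl diacetate | CC(=O)OC[C@](O)([C@@H](Cc3cc(OC)c(C)cc3O)OC(C)=O)[C@]12CC[C@](C)(C[C@@H](/C=C(\C)CCC=C(C)C)O1)O2 | intermediate
32 | (2S,3R)-2-Bk-2-hydroxy-4-(4-methyl-3,6-dioxocyclohexa-1,4-dien-1-yl)butane-1,3-diyl diacetate | CC(=O)OC[C@](O)([C@@H](CC3=CC(=O)C(C)=CC3=O)OC(C)=O)[C@]12CC[C@](C)(C[C@@H](/C=C(\C)CCC=C(C)C)O1)O2 | intermediate
33 | (2S,3R)-2-Bk-4-(2,5-dihydroxy-4-methylphenyl)-2-hydroxybutane-1,3-diyl diacetate | CC(=O)OC[C@](O)([C@@H](Cc1cc(O)c(C)cc1O)OC(C)=O)[C@]12CC[C@](C)(C[C@@H](/C=C(\C)CCC=C(C)C)O1)O2 | target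

## Step count and risks

Total step count: 18.
Longest linear sequence: 14 steps (1, 2, 3, 6, 7, 8, 10, 11, 12, 13, 14, 16, 17, 18) from (R)-linalool.

**Step 16 (key step).** The chromium-bound dienylketene may be intercepted by the free tertiary C3 hydroxyl to give a six-membered lactone. Insertion at the crowded homopropargylic alkyne may also stall or run on to two-alkyne and cyclobutenone products.
Fallback, setting out from 15 (with 14 as coupling partner) and returning at 32: the arene is brought in preformed as its dimethyl ether.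
- Commercial 2,5-dimethoxytoluene is chloromethylated (paraformaldehyde, HCl) to 1-(chloromethyl)-2,5-dimethoxy-4-methylbenzene F1, which with Zn and LiCl in THF gives (2,5-dimethoxy-4-methylbenzyl)zinc chloride F2.
- Addition of F2 to 15 gives racemic 3-bromo-1-(2,5-dimethoxy-4-methylphenyl)but-3-en-2-ol F3. Dess–Martin oxidation gives 3-bromo-1-(2,5-dimethoxy-4-methylphenyl)but-3-en-2-one F4. Reduction with (S)-2-methyl-CBS-oxazaborolidine and catecholborane, with the bromoalkenyl group as the large substituent, gives (2R)-3-bromo-1-(2,5-dimethoxy-4-methylphenyl)but-3-en-2-ol F5.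
- Under the conditions of step 10, F5 is converted into its dilithio derivative F6, which adds to lactone 14 to give the open-chain trihydroxy enone F7 and, with PPTS, the bicyclic ketal (2R)-3-Bk-1-(2,5-dimethoxy-4-methylphenyl)but-3-en-2-ol F8.
- The conditions of steps 12, 13 and 14 then give the epoxy alcohol (1R)-1-[(2S)-2-Bk-oxiran-2-yl]-2-(2,5-dimethoxy-4-methylphenyl)ethan-1-ol F9, the monoacetate (2S,3R)-2-Bk-4-(2,5-dimethoxy-4-methylphenyl)-2,3-dihydroxybutyl acetate F10 and the diacetate (2S,3R)-2-Bk-4-(2,5-dimethoxy-4-methylphenyl)-2-hydroxybutane-1,3-diyl diacetate F11.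
- (NH4)2Ce(NO3)6 in MeCN/H2O oxidises the 1,4-dimethoxyarene of F11 to quinone 32, from which step 18 follows.

**Step 10.** The dilithio reagent may be quenched before it adds. The tetrahedral adduct may collapse early and allow a second addition. The enone may also polymerise or undergo conjugate addition under acid instead of closing the ketal.
Fallback, setting out from 14 and 17 and returning at 20: the C3–C4 bond is made at the aldehyde oxidation level and oxidised afterwards.
- 14 is silylated (Et3SiCl, imidazole) to (5R)-5-[(2S,3E)-4,8-dimethyl-2-(triethylsilyloxy)nona-3,7-dien-1-yl]-5-methyldihydrofuran-2(3H)-one F12 and reduced with iBu2AlH at −78 °C to the lactol (5R)-5-[(2S,3E)-4,8-dimethyl-2-(triethylsilyloxy)nona-3,7-dien-1-yl]-5-methyltetrahydrofuran-2-ol F13.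
- 17 is silylated to (3R)-2-bromo-3-(triethylsilyloxy)-6-(trimethylsilyl)hex-1-en-5-yne F14.
- Nozaki–Hiyama–Kishi coupling (CrCl2, NiCl2 as catalyst, DMSO) of F14 with the open hydroxy aldehyde form of F13 gives (4R,9R,11S,12E)-4,11-bis(triethylsilyloxy)-9,13,17-trimethyl-5-methylidene-1-(trimethylsilyl)octadeca-12,16-dien-1-yne-6,9-diol F15 as a mixture at C6 of that chain.
- Dess–Martin oxidation gives (4R,9R,11S,12E)-9-hydroxy-4,11-bis(triethylsilyloxy)-9,13,17-trimethyl-5-methylidene-1-(trimethylsilyl)octadeca-12,16-dien-1-yn-6-one F16.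
- PPTS in MeOH/CH2Cl2 removes both silyl ethers and closes the ketal to 20.

**Step 9.** The labile α-bromo enal may polymerise under the basic copper alkoxide conditions, or the addition may proceed with poor facial selectivity.
Fallback, setting out from 15 and returning at 17: the C2 stereocentre is set by ketone reduction instead of by C–C bond formation.
- Zn-mediated Barbier addition of 3-bromo-1-(trimethylsilyl)prop-1-yne to 15 in THF/aq NH4Cl gives racemic 2-bromo-6-(trimethylsilyl)hex-1-en-5-yn-3-ol F17.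
- Dess–Martin oxidation gives 2-bromo-6-(trimethylsilyl)hex-1-en-5-yn-3-one F18, which is used at once because it can isomerise to the allenyl ketone.
- Reduction with (S)-2-methyl-CBS-oxazaborolidine and catecholborane, with the bromoalkenyl group as the large substituent, gives (R)-17.

## Further compounds

F1 | step 16 | 1-(chloromethyl)-2,5-dimethoxy-4-methylbenzene | COc1cc(C)c(OC)cc1CCl
F2 | step 16 | (2,5-dimethoxy-4-methylbenzyl)zinc chloride | COc1cc(C)c(OC)cc1C[Zn]Cl
F3 | step 16 | racemic 3-bromo-1-(2,5-dimethoxy-4-methylphenyl)but-3-en-2-ol | COc1cc(C)c(OC)cc1CC(O)C(Br)=C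
F4 | step 16 | 3-bromo-1-(2,5-dimethoxy-4-methylphenyl)but-3-en-2-one | COc1cc(C)c(OC)cc1CC(=O)C(Br)=C
F5 | step 16 | (2R)-3-bromo-1-(2,5-dimethoxy-4-methylphenyl)but-3-en-2-ol | COc1cc(C)c(OC)cc1C[C@@H](O)C(Br)=C
F6 | step 16 | dilithio derivative of F5 (3-lithioalkene, lithium alkoxide) | [Li]C(=C)[C@H](O[Li])Cc1cc(OC)c(C)cc1OC
F7 | step 16 | (2R,7R,9S,10E)-1-(2,5-dimethoxy-4-methylphenyl)-2,7,9-trihydroxy-7,11,15-trimethyl-3-methylidenehexadeca-10,14-dien-4-one | COc1cc(C)c(OC)cc1C[C@@H](O)C(=C)C(=O)CC[C@@](C)(O)C[C@H](O)/C=C(\C)CCC=C(C)C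
F8 | step 16 | (2R)-3-Bk-1-(2,5-dimethoxy-4-methylphenyl)but-3-en-2-ol | COc3cc(C)c(OC)cc3C[C@@H](O)C(=C)[C@]12CC[C@](C)(C[C@@H](/C=C(\C)CCC=C(C)C)O1)O2
F9 | step 16 | (1R)-1-[(2S)-2-Bk-oxiran-2-yl]-2-(2,5-dimethoxy-4-methylphenyl)ethan-1-ol | COc3cc(C)c(OC)cc3C[C@@H](O)[C@@]4(CO4)[C@]12CC[C@](C)(C[C@@H](/C=C(\C)CCC=C(C)C)O1)O2
F10 | step 16 | (2S,3R)-2-Bk-4-(2,5-dimethoxy-4-methylphenyl)-2,3-dihydroxybutyl acetate | CC(=O)OC[C@](O)([C@H](O)Cc3cc(OC)c(C)cc3OC)[C@]12CC[C@](C)(C[C@@H](/C=C(\C)CCC=C(C)C)O1)O2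
F11 | step 16 | (2S,3R)-2-Bk-4-(2,5-dimethoxy-4-methylphenyl)-2-hydroxybutane-1,3-diyl diacetate | CC(=O)OC[C@](O)([C@@H](Cc3cc(OC)c(C)cc3OC)OC(C)=O)[C@]12CC[C@](C)(C[C@@H](/C=C(\C)CCC=C(C)C)O1)O2
F12 | step 10 | (5R)-5-[(2S,3E)-4,8-dimethyl-2-(triethylsilyloxy)nona-3,7-dien-1-yl]-5-methyldihydrofuran-2(3H)-one | CC(C)=CCC/C(C)=C/[C@@H](O[Si](CC)(CC)CC)C[C@@]1(C)CCC(=O)O1
F13 | step 10 | (5R)-5-[(2S,3E)-4,8-dimethyl-2-(triethylsilyloxy)nona-3,7-dien-1-yl]-5-methyltetrahydrofuran-2-ol | CC(C)=CCC/C(C)=C/[C@@H](O[Si](CC)(CC)CC)C[C@@]1(C)CCC(O)O1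
F14 | step 10 | (3R)-2-bromo-3-(triethylsilyloxy)-6-(trimethylsilyl)hex-1-en-5-yne | C[Si](C)(C)C#CC[C@@H](O[Si](CC)(CC)CC)C(Br)=C
F15 | step 10 | (4R,9R,11S,12E)-4,11-bis(triethylsilyloxy)-9,13,17-trimethyl-5-methylidene-1-(trimethylsilyl)octadeca-12,16-dien-1-yne-6,9-diol, both C6 epimers | C[Si](C)(C)C#CC[C@@H](O[Si](CC)(CC)CC)C(=C)C(O)CC[C@@](C)(O)C[C@H](O[Si](CC)(CC)CC)/C=C(\C)CCC=C(C)C
F16 | step 10 | (4R,9R,11S,12E)-9-hydroxy-4,11-bis(triethylsilyloxy)-9,13,17-trimethyl-5-methylidene-1-(trimethylsilyl)octadeca-12,16-dien-1-yn-6-one | C[Si](C)(C)C#CC[C@@H](O[Si](CC)(CC)CC)C(=C)C(=O)CC[C@@](C)(O)C[C@H](O[Si](CC)(CC)CC)/C=C(\C)CCC=C(C)C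
F17 | step 9 | racemic 2-bromo-6-(trimethylsilyl)hex-1-en-5-yn-3-ol | C[Si](C)(C)C#CCC(O)C(Br)=C
F18 | step 9 | 2-bromo-6-(trimethylsilyl)hex-1-en-5-yn-3-one | C[Si](C)(C)C#CCC(=O)C(Br)=C
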